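**Retrosynthetic overview** (ring A = meta-bridged trioxygenated ring, B = para-phenylene, C = ortho-bridged trioxygenated ring, D = ortho-phenylene)

1. Rings A and C are both 3-aryloxycatechols. The outer OH of each (ring A: on the carbon meta to the benzylic carbon; ring C: on the carbon para to the benzylic carbon) sits at the only free C–H ortho to the inner phenol oxygen, so both are installed last: 19 ⇐ bis(silylene) 18 ⇐ double silanol-directed Pd C–H oxygenation of macrocyclic bisphenol 14.
2. 14 ⇐ (BBr3; H2) stilbene 12 ⇐ McMurry closure of the 17-membered ring from dialdehyde 11; the two carbons of the B–C bridge are the formyl carbons that activated the two SNAr reactions.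
3. 11 ⇐ A–D ethano bridge from ethynyltrimethylsilane: two Sonogashira couplings (on 3, then with 6) and an aldehyde-sparing hydrogenation.
4. Diaryl ethers A–O–B and C–O–D by SNAr: 1 + 2 → 3 and 4 + 5 → 6.
5. Ring order: the four benzene rings are bought; the macrocycle closes in step 6; two temporary dioxasilole rings form in step 10.

Key step: step 10

Remark: the target SMILES has no stereocentre and no fixed axis is assumed, so no asymmetric step is needed; the alkene geometry of 12 is erased in step 7.

**Step 1**
Reactants: 1 5-bromo-2-methoxyphenol; 2 4-fluorobenzaldehyde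
Product: 3 4-(5-bromo-2-methoxyphenoxy)benzaldehyde
Conditions: K2CO3, DMF, 130 °C
Reagents that add atoms: none
Why: SNAr, the para-formyl group activates the C–F bond of 2 toward the phenoxide of 1, and the aryl bromide is inert without a metal catalyst.

**Step 2**
Reactants: 4 2-iodophenol; 5 2-fluoro-3-methoxybenzaldehyde
Product: 6 2-(2-iodophenoxy)-3-methoxybenzaldehyde
Conditions: Cs2CO3, DMF, 100 °C
Reagents that add atoms: none
Why: SNAr, the ortho-formyl group activates the fluoride of 5 toward the caesium phenoxide of 4, and the C–I bond is untouched under metal-free conditions.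

**Step 3**
Reactants: 3; 7 ethynyltrimethylsilane
Product: 8 4-{2-methoxy-5-[(trimethylsilyl)ethynyl]phenoxy}benzaldehyde
Conditions: Pd(PhCN)2Cl2 (cat.), P(t-Bu)3 (cat.), CuI (cat.), i-Pr2NH, dioxane, rt
Reagents that add atoms: none
Why: Sonogashira coupling, the electron-rich Pd/P(t-Bu)3 catalyst should insert into the anisole-type C–Br bond at room temperature and the aldehyde is tolerated.

**Step 4**
Reactants: 8; 6
Product: 10 diarylalkyne dialdehyde 2-(2-{[3-(4-formylphenoxy)-4-methoxyphenyl]ethynyl}phenoxy)-3-methoxybenzaldehyde, via terminal alkyne 9 (not isolated)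
Conditions: PdCl2(PPh3)2 (cat.), CuI (cat.), CsF, Et3N, DMF–H2O, 50 °C
Reagents that add atoms: none
Why: fluoride-triggered desilylation releases alkyne 9 slowly, which suppresses its oxidative dimerisation, and 9 undergoes Sonogashira coupling with the reactive aryl iodide 6.

**Step 5**
Reactants: 10
Product: 11 bibenzyl dialdehyde 2-(2-{2-[3-(4-formylphenoxy)-4-methoxyphenyl]ethyl}phenoxy)-3-methoxybenzaldehyde
Conditions: H2 (1 atm), 10% Pd/C, Ph2S (cat.), EtOAc, rt
Reagents that add atoms: none
Why: catalytic hydrogenation on sulfide-poisoned Pd/C should saturate the alkyne while leaving aromatic aldehydes and aryl ethers intact.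

**Step 6**
Reactants: 11
Product: 12 macrocyclic stilbene bis(methyl ether), the 17-membered ring with a C=C between rings B and C (expected and drawn as Z; either geometry serves)
Conditions: TiCl4, Zn, pyridine, THF, reflux, slow addition of 11 (high dilution)
Reagents that add atoms: none
Why: intramolecular McMurry coupling, low-valent titanium joins the two aryl aldehydes through a pinacolate and deoxygenates it, and high dilution favours closure of the 17-membered ring over oligomers.

**Step 7**
Reactants: 12
Product: 13 macrocyclic bis(bibenzyl) bis(methyl ether)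
Conditions: H2 (1 atm), 10% Pd/C, EtOAc–THF, rt
Reagents that add atoms: none
Why: catalytic hydrogenation of the stilbene C=C, with no other reducible group present.

**Step 8**
Reactants: 13
Product: 14 macrocyclic bisphenol (the target without its two outer hydroxyls)
Conditions: BBr3, CH2Cl2, −78 °C → rt; then H2O
Reagents that add atoms: none
Why: Lewis acid demethylation of the two aryl methyl ethers, with the diaryl ether bonds inert to BBr3.

**Step 9**
Reactants: 14
Product: 16 bis(di-tert-butylhydroxysilyl) ether of 14, via bis(silyl triflate) 15 (not isolated)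
Conditions: t-Bu2Si(OTf)2 (excess), 2,6-lutidine, CH2Cl2, 0 °C → rt; then H2O, THF
Reagents that add atoms: di-tert-butylsilyl bis(trifluoromethanesulfonate) CC(C)(C)[Si](OS(=O)(=O)C(F)(F)F)(OS(=O)(=O)C(F)(F)F)C(C)(C)C; water O
Why: O-silylation of each phenol by the silyl bis(triflate), where the tert-butyl groups block a second aryloxide substitution, and hydrolysis of the remaining Si–OTf gives a silanol too hindered to condense.

**Step 10**
Reactants: 16
Product: 18 bis(di-tert-butylsilylene) derivative of the target (both catechols as 2,2-di-tert-butyl-1,3,2-benzodioxasiloles), via bis(acetoxy) bis(silanol) 17 (not isolated)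
Conditions: Pd(OPiv)2 (10 mol%), PhI(OAc)2 (4–5 equiv), PhMe, 100 °C
Reagents that add atoms: (diacetoxyiodo)benzene CC(=O)OI(OC(C)=O)c1ccccc1
Why: Each Si–OH binds Pd(II) and delivers it by concerted metalation–deprotonation to the one free C–H ortho to the silyloxy oxygen (six-membered Pd–O–Si–O–C–C palladacycle), PhI(OAc)2 oxidises the metal to Pd(IV), and C–OAc reductive elimination gives the ortho-acetoxy silanol 17. The silanol then displaces the acetyl group with loss of AcOH, closing on each of rings A and C a five-membered 1,3,2-benzodioxasilole by condensation at silicon. The closest known reaction type is the silanol-directed Pd-catalysed ortho C–H oxygenation of phenols to silicon-protected catechols, run here at two sites in one flask. No stereocentre is formed. The step needs site selectivity, which the substrate secures: on both rings the other ortho position carries the diaryl ether oxygen, and the nearest C–H bonds of rings B and D would require nine-membered palladacycles. It also needs the new electron-rich catechols to survive the iodine(III) oxidant, which the silylene bridge formed in situ should ensure.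

**Step 11**
Reactants: 18
Product: 19 target CNP0114693.0
Conditions: HF·pyridine, THF, 0 °C → rt, under argon
Reagents that add atoms: none
Why: fluoride cleavage of both silylene bridges, driven by Si–F bond formation, under non-basic conditions that should spare the oxidation-prone catechols.

**Compound list**

1 | 5-bromo-2-methoxyphenol | COc1ccc(Br)cc1O | starting material
2 | 4-fluorobenzaldehyde | O=Cc1ccc(F)cc1 | starting material
3 | 4-(5-bromo-2-methoxyphenoxy)benzaldehyde | COc1ccc(Br)cc1Oc1ccc(C=O)cc1 | intermediate
4 | 2-iodophenol | Oc1ccccc1I | starting material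
5 | 2-fluoro-3-methoxybenzaldehyde | COc1cccc(C=O)c1F | starting material
6 | 2-(2-iodophenoxy)-3-methoxybenzaldehyde | COc1cccc(C=O)c1Oc1ccccc1I | intermediate
7 | ethynyltrimethylsilane | C#C[Si](C)(C)C | starting material
8 | 4-{2-methoxy-5-[(trimethylsilyl)ethynyl]phenoxy}benzaldehyde | COc1ccc(C#C[Si](C)(C)C)cc1Oc1ccc(C=O)cc1 | intermediate
9 | 4-(5-ethynyl-2-methoxyphenoxy)benzaldehyde | COc1ccc(C#C)cc1Oc1ccc(C=O)cc1 | intermediate (not isolated)
10 | diarylalkyne dialdehyde | COc1ccc(cc1Oc1ccc(C=O)cc1)C#Cc1ccccc1Oc1c(OC)cccc1C=O | intermediate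
11 | bibenzyl dialdehyde | COc1ccc(cc1Oc1ccc(C=O)cc1)CCc1ccccc1Oc1c(OC)cccc1C=O | intermediate
12 | macrocyclic (Z)-stilbene bis(methyl ether) | COc1ccc2cc1Oc1ccc(cc1)/C=C\c1cccc(OC)c1Oc1ccccc1CC2 | intermediate
13 | macrocyclic bis(bibenzyl) bis(methyl ether) | COc1ccc2cc1Oc1ccc(cc1)CCc1cccc(OC)c1Oc1ccccc1CC2 | intermediate
14 | macrocyclic bisphenol | Oc1ccc2cc1Oc1ccc(cc1)CCc1cccc(O)c1Oc1ccccc1CC2 | intermediate
15 | bis(di-tert-butylsilyl triflate) ether of 14 | CC(C)(C)[Si](OS(=O)(=O)C(F)(F)F)(Oc1ccc2cc1Oc1ccc(cc1)CCc1cccc(O[Si](OS(=O)(=O)C(F)(F)F)(C(C)(C)C)C(C)(C)C)c1Oc1ccccc1CC2)C(C)(C)C | intermediate (not isolated)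
16 | bis(di-tert-butylhydroxysilyl) ether of 14 | CC(C)(C)[Si](O)(Oc1ccc2cc1Oc1ccc(cc1)CCc1cccc(O[Si](O)(C(C)(C)C)C(C)(C)C)c1Oc1ccccc1CC2)C(C)(C)C | intermediate
17 | bis(ortho-acetoxy) bis(silanol) | CC(=O)Oc1cc2cc(c1O[Si](O)(C(C)(C)C)C(C)(C)C)Oc1ccc(cc1)CCc1ccc(OC(C)=O)c(O[Si](O)(C(C)(C)C)C(C)(C)C)c1Oc1ccccc1CC2 | intermediate (not isolated)
18 | bis(di-tert-butylsilylene)-protected target | CC(C)(C)[Si]1(C(C)(C)C)Oc2cc3cc(c2O1)Oc1ccc(cc1)CCc1ccc2O[Si](C(C)(C)C)(C(C)(C)C)Oc2c1Oc1ccccc1CC3 | intermediate
19 | CNP0114693.0 | Oc1cc2cc(c1O)Oc1ccc(cc1)CCc1ccc(O)c(O)c1Oc1ccccc1CC2 | target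

**Step count and risks**

Total steps: 11. Longest linear sequence: 10 (steps 1, 3–11).

Steps most likely to fail:

1. Step 10. The iodine(III) oxidant may attack the electron-rich diaryl ether rings, or the reaction may stall after the first oxygenation because the flanking aryloxy group slows palladation. Fallback, from 14 back to 19: 14 is formylated at the same two ortho C–H positions by magnesium-mediated ortho-formylation (MgCl2, Et3N, paraformaldehyde, MeCN, reflux) to give bis(salicylaldehyde) F1. A Dakin oxidation (aq. H2O2, boric acid, THF) then converts both formyl groups into bis(aryl formate) F2, which is hydrolysed on degassed dilute-acid work-up to 19.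

2. Step 6. Intermolecular carbonyl coupling (oligomerisation) may outrun ring closure, or the reaction may stop at the pinacol stage. Fallback, from 11 back to 13, closing the ring by an sp3–sp3 bond with no alkene: NaBH4 in MeOH–THF reduces 11 to bibenzyl diol F3, PBr3 in CH2Cl2 gives bis(benzyl bromide) F4, and an intramolecular Wurtz-type coupling (Na, tetraphenylethylene, THF, −78 °C, high dilution) gives 13 directly, so step 7 is skipped.

3. Step 5. Chemoselectivity may be lost, with partial reduction of the aryl aldehydes or stalling at the stilbene. Fallback, from 10 back to 11, a redox detour that removes the aldehydes before hydrogenation: NaBH4 reduces 10 to alkyne diol F5, hydrogenation (H2, Pd/C, EtOAc with a trace of Et3N) gives bibenzyl diol F3, and MnO2 in CH2Cl2 re-oxidises both benzylic alcohols to 11.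

**Further compounds**

F1 | step 10 | macrocyclic bis(salicylaldehyde) | O=Cc1cc2cc(c1O)Oc1ccc(cc1)CCc1ccc(C=O)c(O)c1Oc1ccccc1CC2
F2 | step 10 | macrocyclic bis(aryl formate) | O=COc1cc2cc(c1O)Oc1ccc(cc1)CCc1ccc(OC=O)c(O)c1Oc1ccccc1CC2
F3 | step 6 | bibenzyl diol | COc1ccc(cc1Oc1ccc(CO)cc1)CCc1ccccc1Oc1c(OC)cccc1CO
F4 | step 6 | bis(benzyl bromide) | COc1ccc(cc1Oc1ccc(CBr)cc1)CCc1ccccc1Oc1c(OC)cccc1CBr
F5 | step 5 | alkyne diol | COc1ccc(cc1Oc1ccc(CO)cc1)C#Cc1ccccc1Oc1c(OC)cccc1CO
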